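## The problem

Compound 17 is a 3,3,5,5-tetrasubstituted 1,2-dioxolane. With the ring numbered O1–O2–C3–C4–C5, C3 carries a methyl group and the acetic acid arm (C2, C1), and C5 carries a methyl group and the chain C6–C17, which has methyl-bearing stereocentres at C7 (S) and C9 (R) and a phenyl group on C17. The carbon skeleton is one chain, so the task is to place an O–O bridge between two fully substituted carbons, C3 and C5. Neither has a hydrogen atom or a neighbouring functional group through which its configuration could be corrected afterwards.

Four stereocentres must be set. The anti-1,3-dimethyl pair C7/C9 lies in an unfunctionalised hydrocarbon stretch and has to come from reagent- or catalyst-controlled C–C bond formation. The ring pair C3/C5 must be (3R,5R), with the two methyl groups cis. C9 can influence only C7. C7 is separated from C5 by the C6 methylene group and can bias a reaction at C5 only weakly. C3 and C5 control each other only across C4, where methyl competes with a CH2R group of similar size.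

The O–O bond will not survive hydrides, hydrogenation, phosphines, low-valent metals or Lewis acids at ambient temperature. A carbonyl group at C1 also puts the peroxide β to an enolisable position, so strong base can open the ring by β-elimination. The ring should therefore be made late and be followed only by mild, non-reducing steps. The alkylbenzene terminus is robust, but it is a weak π-nucleophile with benzylic C–H bonds, which matters in cationic and strongly oxidising steps.

The feature that allows a convergent key step is this: C4–C5, with the C5 methyl group and the chain, is the terminal carbon pair of a 2-methylalk-1-ene. C3, with its methyl group, its two-carbon arm and both ring oxygens, is a methyl ketone at the peroxyketal oxidation level. A peroxycarbenium ion at C3 can take up the alkene C4=C5 and form C3–C4 and O1–C5 in one operation.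

## Retrosynthesis

**Oxidation level of C1 (17 ⇒ 15 ⇒ 14).** No skeletal bond is cut; the carboxyl group is traced back through aldehyde 16 to primary alcohol 15 and its silyl ether 14. Carrying C1 as an ester through the ring-forming step would save a step, but it is set aside for three reasons:
- an ester carbonyl two atoms from the cationic C3 would acidify the C2 protons, so the ion could collapse to a conjugated enol peroxide;
- it would offer the Lewis acid a chelating site;
- at the hydroperoxide stage it could close to a peroxylactone.

A silyl-protected alcohol turns the ionised fragment into an ordinary dialkyl ketone peroxyketal. The price is a fluoride deprotection and an oxidation after the ring is formed, both compatible with a tetrasubstituted dialkyl peroxide. Alcohol 15 is also the most convenient stage for chromatographic separation of the ring diastereomers.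

**Key disconnection (14 ⇒ 9 + 13).** The bonds C3–C4 and O1–C5 are cut, giving alkene 9 (C4–C17) and silylperoxy ketal 13 (C1–C3 with both oxygens). The neighbouring cut, C4–C5 and O2–C3, would place the peroxide on the chain fragment and carry it there through several steps. The chosen cut keeps the valuable chain as a plain hydrocarbon alkene until the union and builds the peroxide on a five-carbon fragment from a commodity alcohol. Both precursors are acyclic; 13 has no stereocentre that matters and 9 has only C7 and C9. The forward reaction must give Markovnikov attack of the alkene on the C3 cation and capture of the tertiary C5 cation by oxygen faster than proton loss. It is not expected to control C3 or C5.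

**Peroxyketal (13 ⇒ 12 ⇒ 11 ⇒ 10).** The O–Si bond of 13 is cut to hydroperoxy ketal 12. The C3–O bonds of 12 are traced to the C=CH2 bond of alkene 11 by ozonolysis in methanol, and 11 is the silyl ether of 3-methylbut-3-en-1-ol 10. Ozonolysis is preferred to perhydrolysis of a ketone or ketal because it introduces exactly one hydroperoxy and one methoxy group under neutral conditions. The only demand is that the primary ozonide cleaves towards the more substituted carbonyl oxide.

**Alkene (9 ⇒ 8).** The C4=C5 double bond is cut to methyl ketone 8 by a Wittig methylenation. A methyl ketone is the natural product of a conjugate addition to an enone, and the nearest stereocentre is β to the carbonyl and cannot epimerise.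

**C7 (8 ⇒ 7 ⇒ 5 + 6).** The C7–CH3 bond is cut, giving (E)-enone 7 and a methyl nucleophile. Cutting C6–C7 or C7–C8 by alkylation would need an auxiliary and extra redox steps. Enone 7 has one stereocentre fewer and comes from aldehyde 5 and the stabilised ylide 6 by cutting the C5=C6 bond of 7 (enone numbering C3=C4). The forward addition must be 1,4-selective and catalyst-controlled, since C9 is too remote to help.

**C9 (5 ⇒ 4 ⇒ 3 + 2, 3 ⇒ 1).** Aldehyde 5 is the reduction product of methyl ester 4. In 4 the C9–C10 bond is cut, giving methyl crotonate 2 and Grignard reagent 3 from (8-bromooctyl)benzene 1. Adding the long chain to crotonate, rather than methyl to a long-chain enoate, saves the two steps needed to make that enoate. It asks the catalyst to distinguish the faces of a small β-methyl enoate.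

## Roads not taken

**Alternative 1: iterative boronic ester homologation for the chain.** The cut runs through C9–C10, C8–C9, C7–C8 and C6–C7. In the forward direction the pinacol boronic ester A1 of the 8-phenyloctyl group would be homologated four times. Carbenoids from lithiated ethyl 2,4,6-triisopropylbenzoate (configured by sparteine-mediated lithiation or by tin–lithium exchange) insert the CH(CH3) units C9 and C7. Chloromethyllithium, LiCH2Cl, inserts the methylene groups C8 and C6. The product is primary boronic ester A2.
- Merits: each stereocentre is set under reagent control, independently of the other, with a fidelity that two catalytic conjugate additions are unlikely to match. The anti pattern needs only a change of carbenoid enantiomer. A2 would reach alkene 9 in one Zweifel olefination with isopropenyllithium.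
- Weak points: four cryogenic organolithium operations and stoichiometric chiral diamine or stannane for two methyl groups. It does not address the dioxolane, so a ring-forming key step is still needed and the alternative replaces only steps 1–5.
- Comparison: it would be about six operations to 9 against five. It is better in stereochemical purity of the chain. The chosen plan answers with catalytic chirality from one ligand enantiomer and fewer operations. If the conjugate additions prove insufficiently selective, this is the replacement to adopt.

**Alternative 2: the same annulation with the roles reversed.** The cut is C4–C5 and O2–C3. The triethylsilylperoxy ketal A3 of the chain ketone would be ionised with SnCl4 and intercepted by alkene 11, giving silyl ether A4, which is the same structure as 14.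
- Merits: same reaction class and same endgame. The valuable component is the electrophile and can be consumed completely by an excess of the one-step alkene 11. The chain carries no acid-sensitive double bond when the Lewis acid is present. In these respects it is as good as or better than the chosen plan.
- Weak points: the peroxide must be installed on the chain fragment. The cleanest entry to A3 is methanolic ozonolysis of alkene 9 followed by silylation, so the sequence passes through 9 and adds two steps of peroxide handling on the most expensive intermediate. The homoallylic silyloxy group also makes 11 a somewhat poorer nucleophile than 9. Ring stereocontrol is equally absent.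
- Comparison: the chosen plan has a longest linear sequence shorter by two steps and does its peroxide chemistry on a cheap five-carbon fragment, which can likewise be used in excess. Alternative 2 is retained as the fallback for the key step.

**Alternative 3: radical oxygenation of a vinylcyclopropane.** The cut is O1–C5 and O2–C3, with both oxygens from O2. A phenylthiyl radical (diphenyl disulfide, initiator, light) would add to the vinyl group of cyclopropane A5. The ring would open to the tertiary C5 radical, O2 would be trapped, and the peroxyl radical would close 5-exo onto the allyl sulfide and expel the thiyl radical, giving vinyl dioxolane A6.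
- Merits: neutral conditions, no Lewis acid and no cations, so alkene isomerisation, hydrochlorination and arene alkylation cannot occur. In functional-group tolerance it is better than the chosen key step.
- Weak points: A5 has two quaternary cyclopropane carbons and must be built linearly on the chain, several steps beyond ketone 8. The chair-like 5-exo transition state distinguishes methyl from CH2R poorly at both ends, so ring diastereocontrol is no better. The vinyl group must then become CH2CO2H by hydroboration in the presence of the peroxide and oxidation.
- Comparison: the chosen plan is convergent, reaches the same oxidation-level endgame without a borane step next to the O–O bond, and is shorter. It accepts the risks of cationic chemistry in exchange.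

Key step: step 9

Assumption: the sense of induction in steps 1 and 4 is assigned from the usual behaviour of CuBr/Josiphos catalysts with (E)-configured acceptors; if the first run of either step gives the opposite configuration, the mirror-image ligand is used in that step and nothing else changes.

Remark on names: (S,R)-Josiphos is (S)-1-[(R)-2-(diphenylphosphino)ferrocenyl]ethyldicyclohexylphosphine, C36H44FeP2. C3 is 3S in 14 and 15 and 3R in 16 and 17 only because the oxidised arm outranks C4 in the sequence rule; the spatial arrangement is the same.

## Route

Step 1
Reactants: 1 (8-bromooctyl)benzene; 2 methyl (2E)-but-2-enoate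
Product: 4 methyl (3R)-3-methyl-11-phenylundecanoate, via 8-phenyloctylmagnesium bromide 3 (not isolated)
Conditions: Mg, Et2O, reflux; then 2, CuBr·SMe2 (1 mol%), (S,R)-Josiphos (1.2 mol%), tBuOMe, −75 °C; aq. NH4Cl
Reagents that add atoms: none
Why: Copper-catalysed asymmetric conjugate addition of a primary alkyl Grignard reagent to an (E)-enoate; the chiral CuBr/Josiphos complex selects the enoate face and so sets C9 (3R in 4), and tBuOMe at −75 °C suppresses 1,2-addition.

Step 2
Reactants: 4 methyl (3R)-3-methyl-11-phenylundecanoate
Product: 5 (3R)-3-methyl-11-phenylundecanal
Conditions: i-Bu2AlH (1.05 equiv), CH2Cl2, −78 °C; MeOH, then aq. KNaC4H4O6 (potassium sodium tartrate)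
Reagents that add atoms: none
Why: Partial reduction of a methyl ester with i-Bu2AlH at −78 °C stops at the aluminium hemiacetal, which gives the aldehyde on work-up; the stereocentre is β to the carbonyl, not enolisable, and is untouched.

Step 3
Reactants: 5 (3R)-3-methyl-11-phenylundecanal; 6 1-(triphenyl-λ5-phosphanylidene)propan-2-one
Product: 7 (3E,6R)-6-methyl-14-phenyltetradec-3-en-2-one
Conditions: CH2Cl2, rt to 40 °C
Reagents that add atoms: none
Why: Wittig olefination with a stabilised acyl ylide, which with an unhindered aliphatic aldehyde should give the (E)-enone with high selectivity.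

Step 4
Reactants: 7 (3E,6R)-6-methyl-14-phenyltetradec-3-en-2-one
Product: 8 (4S,6R)-4,6-dimethyl-14-phenyltetradecan-2-one
Conditions: MeMgBr (1.2 equiv, Et2O), CuBr·SMe2 (5 mol%), (S,R)-Josiphos (6 mol%), tBuOMe, −75 °C; aq. NH4Cl
Reagents that add atoms: methylmagnesium bromide, C[Mg]Br
Why: Copper-catalysed asymmetric conjugate addition of MeMgBr to an acyclic aliphatic enone; C7 (4S in 8) is set under catalyst control because the existing centre is two atoms from the reacting β-carbon, and the same ligand enantiomer as in step 1 gives the anti array because methyl is now the nucleophile.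

Step 5
Reactants: 8 (4S,6R)-4,6-dimethyl-14-phenyltetradecan-2-one
Product: 9 (4S,6R)-2,4,6-trimethyl-14-phenyltetradec-1-ene
Conditions: Ph3PCH3Br, KOtBu, THF, 0 °C to rt
Reagents that add atoms: methyltriphenylphosphonium bromide, C[P+](c1ccccc1)(c1ccccc1)c1ccccc1.[Br-]
Why: Wittig methylenation of a methyl ketone with the non-stabilised ylide; the nearest stereocentre is β to the carbonyl group and cannot epimerise under the basic conditions.

Step 6
Reactants: 10 3-methylbut-3-en-1-ol
Product: 11 tert-butyl[(3-methylbut-3-en-1-yl)oxy]diphenylsilane
Conditions: TBDPSCl, imidazole, CH2Cl2, rt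
Reagents that add atoms: tert-butyl(chloro)diphenylsilane, CC(C)(C)[Si](Cl)(c1ccccc1)c1ccccc1
Why: Standard silylation of a primary alcohol; the TBDPS ether is chosen because it should survive ozone and SnCl4 at −78 °C and is removed by fluoride without touching a peroxide.

Step 7
Reactants: 11 tert-butyl[(3-methylbut-3-en-1-yl)oxy]diphenylsilane
Product: 12 tert-butyl(3-hydroperoxy-3-methoxybutoxy)diphenylsilane (racemic)
Conditions: O3, CH2Cl2/MeOH (4:1), −78 °C, Sudan Red 7B as end-point indicator; N2 purge, no reductant
Reagents that add atoms: ozone, [O-][O+]=O; methanol, CO
Why: Criegee ozonolysis in methanol: the primary ozonide of a 1,1-disubstituted alkene cleaves mainly to formaldehyde and the more substituted ketone O-oxide, which methanol traps as the α-methoxy hydroperoxide; the indicator dye stops the reaction before the phenyl rings are attacked.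

Step 8
Reactants: 12 tert-butyl(3-hydroperoxy-3-methoxybutoxy)diphenylsilane
Product: 13 tert-butyl{3-methoxy-3-[(triethylsilyl)peroxy]butoxy}diphenylsilane (racemic)
Conditions: Et3SiCl, imidazole, DMF, 0 °C to rt
Reagents that add atoms: chlorotriethylsilane, CC[Si](Cl)(CC)CC
Why: O-Silylation of a hydroperoxide, which is more acidic than an alcohol and silylates readily with a chlorosilane and imidazole; the mixed ketal is stable to these mildly basic conditions.

Step 9
Reactants: 9 (4S,6R)-2,4,6-trimethyl-14-phenyltetradec-1-ene; 13 tert-butyl{3-methoxy-3-[(triethylsilyl)peroxy]butoxy}diphenylsilane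
Product: 14 tert-butyl{2-[(3S,5R)-5-[(2S,4R)-2,4-dimethyl-12-phenyldodecyl]-3,5-dimethyl-1,2-dioxolan-3-yl]ethoxy}diphenylsilane
Conditions: 13 (1.5 equiv), SnCl4 (1.5 equiv), CH2Cl2, −78 °C; quench at −78 °C with aq. NaHCO3; obtained with its three ring diastereomers
Reagents that add atoms: none
Why: SnCl4 removes the methoxy group of 13 and gives a peroxycarbenium ion at C3; the CH2 terminus of 9 adds to it in the Markovnikov sense (C3–C4), and the tertiary C5 cation so formed is captured by the silyl-bearing peroxide oxygen with loss of Et3SiCl (O1–C5). The closest known reaction type is the SnCl4-mediated annulation of triethylsilylperoxy ketals of dialkyl ketones with 1,1-disubstituted alkenes, of which this is a direct case. The dioxolane closes by intramolecular capture of a carbocation by oxygen, the second stage of a stepwise cationic [3+2] annulation. Regioselectivity is required and is secured by the 2-methylalk-1-ene, which can place the positive charge only on the tertiary C5, three atoms from the attacking oxygen. Chemoselectivity is required against the phenyl terminus and the silyl ether; the alkylbenzene is a far poorer nucleophile than the alkene and the TBDPS ether should not ionise at −78 °C. C3 arises from a planar cation whose two alkyl arms differ little, and C5 from a cation whose nearest stereocentre (C7) lies beyond a methylene group, so neither new stereocentre is under effective control and all four ring diastereomers are expected in comparable amounts. Compound 14 is therefore carried forward with its ring diastereomers and the (3S,5R) isomer is secured by separation in step 10.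

Step 10
Reactants: 14 tert-butyl{2-[(3S,5R)-5-[(2S,4R)-2,4-dimethyl-12-phenyldodecyl]-3,5-dimethyl-1,2-dioxolan-3-yl]ethoxy}diphenylsilane (as the diastereomer mixture from step 9)
Product: 15 2-[(3S,5R)-5-[(2S,4R)-2,4-dimethyl-12-phenyldodecyl]-3,5-dimethyl-1,2-dioxolan-3-yl]ethan-1-ol
Conditions: TBAF, AcOH, THF, 0 °C to rt; then SiO2 chromatography and normal-phase preparative HPLC to the single diastereomer
Reagents that add atoms: none
Why: Fluoride cleavage of a primary silyl ether; the tetrasubstituted dioxolane has no hydrogen on its C–O carbons and so cannot undergo base-induced Kornblum–DeLaMare fragmentation, and acetic acid buffers the alkoxide. The hydroxyl group should let the four ring diastereomers be resolved, with cis- and trans-dimethyl isomers distinguished by NOE between the ring methyl groups.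

Step 11
Reactants: 15 2-[(3S,5R)-5-[(2S,4R)-2,4-dimethyl-12-phenyldodecyl]-3,5-dimethyl-1,2-dioxolan-3-yl]ethan-1-ol
Product: 17 2-[(3R,5R)-5-[(2S,4R)-2,4-dimethyl-12-phenyldodecyl]-3,5-dimethyl-1,2-dioxolan-3-yl]acetic acid, via the corresponding aldehyde 16 (not isolated)
Conditions: TEMPO (0.2 equiv), PhI(OAc)2 (2.2 equiv), MeCN/H2O (1:1), rt
Reagents that add atoms: water, O
Why: Oxoammonium (TEMPO/PhI(OAc)2) oxidation of a primary alcohol through the aldehyde hydrate to the carboxylic acid; the fully substituted dialkyl peroxide and the alkylbenzene are inert to the oxoammonium salt, and the weakly acidic medium avoids base-induced β-elimination of the peroxide from aldehyde 16.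

## Compound list

1 | (8-bromooctyl)benzene | BrCCCCCCCCc1ccccc1 | starting material
2 | methyl (2E)-but-2-enoate | C/C=C/C(=O)OC | starting material
3 | bromo(8-phenyloctyl)magnesium (8-phenyloctylmagnesium bromide) | Br[Mg]CCCCCCCCc1ccccc1 | intermediate (not isolated)
4 | methyl (3R)-3-methyl-11-phenylundecanoate | C[C@H](CCCCCCCCc1ccccc1)CC(=O)OC | intermediate
5 | (3R)-3-methyl-11-phenylundecanal | C[C@H](CCCCCCCCc1ccccc1)CC=O | intermediate
6 | 1-(triphenyl-λ5-phosphanylidene)propan-2-one | CC(=O)C=P(c1ccccc1)(c1ccccc1)c1ccccc1 | starting material
7 | (3E,6R)-6-methyl-14-phenyltetradec-3-en-2-one | C[C@H](CCCCCCCCc1ccccc1)C/C=C/C(C)=O | intermediate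
8 | (4S,6R)-4,6-dimethyl-14-phenyltetradecan-2-one | C[C@H](CCCCCCCCc1ccccc1)C[C@H](C)CC(C)=O | intermediate
9 | (4S,6R)-2,4,6-trimethyl-14-phenyltetradec-1-ene | C[C@H](CCCCCCCCc1ccccc1)C[C@H](C)CC(C)=C | intermediate
10 | 3-methylbut-3-en-1-ol | CC(=C)CCO | starting material
11 | tert-butyl[(3-methylbut-3-en-1-yl)oxy]diphenylsilane | CC(=C)CCO[Si](c1ccccc1)(c1ccccc1)C(C)(C)C | intermediate
12 | tert-butyl(3-hydroperoxy-3-methoxybutoxy)diphenylsilane (racemic) | COC(C)(CCO[Si](c1ccccc1)(c1ccccc1)C(C)(C)C)OO | intermediate
13 | tert-butyl{3-methoxy-3-[(triethylsilyl)peroxy]butoxy}diphenylsilane (racemic) | COC(C)(CCO[Si](c1ccccc1)(c1ccccc1)C(C)(C)C)OO[Si](CC)(CC)CC | intermediate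
14 | tert-butyl{2-[(3S,5R)-5-[(2S,4R)-2,4-dimethyl-12-phenyldodecyl]-3,5-dimethyl-1,2-dioxolan-3-yl]ethoxy}diphenylsilane | C[C@H](CCCCCCCCc1ccccc1)C[C@H](C)C[C@]1(C)C[C@](C)(CCO[Si](c2ccccc2)(c2ccccc2)C(C)(C)C)OO1 | intermediate
15 | 2-[(3S,5R)-5-[(2S,4R)-2,4-dimethyl-12-phenyldodecyl]-3,5-dimethyl-1,2-dioxolan-3-yl]ethan-1-ol | C[C@H](CCCCCCCCc1ccccc1)C[C@H](C)C[C@]1(C)C[C@](C)(CCO)OO1 | intermediate
16 | 2-[(3R,5R)-5-[(2S,4R)-2,4-dimethyl-12-phenyldodecyl]-3,5-dimethyl-1,2-dioxolan-3-yl]acetaldehyde | C[C@H](CCCCCCCCc1ccccc1)C[C@H](C)C[C@]1(C)C[C@](C)(CC=O)OO1 | intermediate (not isolated)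
17 | 2-[(3R,5R)-5-[(2S,4R)-2,4-dimethyl-12-phenyldodecyl]-3,5-dimethyl-1,2-dioxolan-3-yl]acetic acid | C[C@H](CCCCCCCCc1ccccc1)C[C@H](C)C[C@]1(C)C[C@](C)(CC(=O)O)OO1 | target

## Step count and risks

Total step count: 11. Longest linear sequence: 8 steps (steps 1–5, 9, 10, 11, from compound 1).

**Step 9 (key step).** Ring closure competes with several other processes: proton loss from the tertiary C5 cation or from the peroxycarbenium ion, Lewis-acid-induced double-bond migration or hydrochlorination of the valuable alkene, and rearrangement of the ionised peroxide. The closure also has no facial preference, so at best about a quarter of the dioxolane formed has the required ring configuration.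

Fallback, with the roles of the fragments exchanged: the route is left at alkene 9. Ozonolysis in CH2Cl2/MeOH at −78 °C would give (4S,6R)-2-hydroperoxy-2-methoxy-4,6-dimethyl-14-phenyltetradecane F1 (both C2 epimers). Silylation with Et3SiCl and imidazole would give triethyl{[(4S,6R)-2-methoxy-4,6-dimethyl-14-phenyltetradecan-2-yl]peroxy}silane F2. SnCl4-mediated annulation of F2 with a large excess of alkene 11, forming C4–C5 and O2–C3, comes back to the route at 14. The chain then meets the Lewis acid only as the electrophile, and the cheap alkene is the excess component.

**Step 10.** The four ring diastereomers may not resolve well, in particular the two cis-dimethyl isomers, which differ only in their relation to the remote C7 centre. Their assignment is also uncertain, because NOE separates cis from trans but not one cis isomer from the other.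

Fallback, by covalent derivatisation: from alcohol 15 as the diastereomer mixture, acylation with 4-bromobenzoyl chloride and pyridine would give 2-[(3S,5R)-5-[(2S,4R)-2,4-dimethyl-12-phenyldodecyl]-3,5-dimethyl-1,2-dioxolan-3-yl]ethyl 4-bromobenzoate F3 and its isomers. These esters are separated by HPLC or crystallisation, and the heavy atom allows the configuration to be assigned by X-ray diffraction. Methanolysis (K2CO3, MeOH) comes back to the route at 15 as the single isomer.

**Step 4.** MeMgBr may add in part to the ketone carbonyl (1,2-addition), and catalyst control over the new centre may be incomplete, leaving the syn diastereomer in the chain.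

Fallback, with a thioester acceptor: from aldehyde 5, Wittig reaction with S-ethyl 2-(triphenyl-λ5-phosphanylidene)ethanethioate would give S-ethyl (2E,5R)-5-methyl-13-phenyltridec-2-enethioate F4. Addition of MeMgBr with CuBr·SMe2/(S,R)-Josiphos in tBuOMe at −75 °C would give S-ethyl (3S,5R)-3,5-dimethyl-13-phenyltridecanethioate F5. Me2CuLi in Et2O at −78 °C converts the thioester to the methyl ketone and comes back at 8.

**Step 1.** The face selection on the small β-methyl enoate by the long-chain Grignard reagent may be insufficient. The wrong C9 epimer would then travel through the route and add to the separation burden in step 10.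

Fallback, with nucleophile and acceptor exchanged: from bromide 1 through Grignard reagent 3, formylation with DMF would give 9-phenylnonanal F6. Wittig reaction with the same thioester ylide would give S-ethyl (2E)-11-phenylundec-2-enethioate F7. Addition of MeMgBr with CuBr·SMe2 and the mirror-image ligand (R,S)-Josiphos would give S-ethyl (3R)-3-methyl-11-phenylundecanethioate F8. Reduction with i-Bu2AlH at −65 °C comes back at aldehyde 5.

**Step 7.** The primary ozonide may partition in part towards formaldehyde O-oxide and the ketone. Methanol may also be lost from the hydroperoxy ketal on silica gel.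

Fallback, by ketal perhydrolysis: from alkene 11, ozonolysis with Me2S work-up would give 4-{[tert-butyl(diphenyl)silyl]oxy}butan-2-one F9. Treatment with HC(OMe)3, MeOH and PPTS would give tert-butyl(3,3-dimethoxybutoxy)diphenylsilane F10. Acid-catalysed exchange of one methoxy group with ethereal H2O2 comes back at 12.

## Further compounds

F1 | step 9 | (4S,6R)-2-hydroperoxy-2-methoxy-4,6-dimethyl-14-phenyltetradecane (C2 epimers) | C[C@H](CCCCCCCCc1ccccc1)C[C@H](C)CC(C)(OC)OO
F2 | step 9 | triethyl{[(4S,6R)-2-methoxy-4,6-dimethyl-14-phenyltetradecan-2-yl]peroxy}silane (C2 epimers) | C[C@H](CCCCCCCCc1ccccc1)C[C@H](C)CC(C)(OC)OO[Si](CC)(CC)CC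
F3 | step 10 | 2-[(3S,5R)-5-[(2S,4R)-2,4-dimethyl-12-phenyldodecyl]-3,5-dimethyl-1,2-dioxolan-3-yl]ethyl 4-bromobenzoate | C[C@H](CCCCCCCCc1ccccc1)C[C@H](C)C[C@]1(C)C[C@](C)(CCOC(=O)c2ccc(Br)cc2)OO1
F4 | step 4 | S-ethyl (2E,5R)-5-methyl-13-phenyltridec-2-enethioate | C[C@H](CCCCCCCCc1ccccc1)C/C=C/C(=O)SCC
F5 | step 4 | S-ethyl (3S,5R)-3,5-dimethyl-13-phenyltridecanethioate | C[C@H](CCCCCCCCc1ccccc1)C[C@H](C)CC(=O)SCC
F6 | step 1 | 9-phenylnonanal | O=CCCCCCCCCc1ccccc1
F7 | step 1 | S-ethyl (2E)-11-phenylundec-2-enethioate | CCSC(=O)/C=C/CCCCCCCCc1ccccc1
F8 | step 1 | S-ethyl (3R)-3-methyl-11-phenylundecanethioate | C[C@H](CCCCCCCCc1ccccc1)CC(=O)SCC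
F9 | step 7 | 4-{[tert-butyl(diphenyl)silyl]oxy}butan-2-one | CC(=O)CCO[Si](c1ccccc1)(c1ccccc1)C(C)(C)C
F10 | step 7 | tert-butyl(3,3-dimethoxybutoxy)diphenylsilane | COC(C)(CCO[Si](c1ccccc1)(c1ccccc1)C(C)(C)C)OC
A1 | alternative 1 | 4,4,5,5-tetramethyl-2-(8-phenyloctyl)-1,3,2-dioxaborolane | CC1(C)OB(CCCCCCCCc2ccccc2)OC1(C)C
A2 | alternative 1 | 2-[(2R,4R)-2,4-dimethyl-12-phenyldodecyl]-4,4,5,5-tetramethyl-1,3,2-dioxaborolane | C[C@H](CCCCCCCCc1ccccc1)C[C@H](C)CB1OC(C)(C)C(C)(C)O1
A3 | alternative 2 | triethyl{[(4S,6R)-2-methoxy-4,6-dimethyl-14-phenyltetradecan-2-yl]peroxy}silane (C2 epimers) | C[C@H](CCCCCCCCc1ccccc1)C[C@H](C)CC(C)(OC)OO[Si](CC)(CC)CC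
A4 | alternative 2 | tert-butyl{2-[(3S,5R)-5-[(2S,4R)-2,4-dimethyl-12-phenyldodecyl]-3,5-dimethyl-1,2-dioxolan-3-yl]ethoxy}diphenylsilane | C[C@H](CCCCCCCCc1ccccc1)C[C@H](C)C[C@]1(C)C[C@](C)(CCO[Si](c2ccccc2)(c2ccccc2)C(C)(C)C)OO1
A5 | alternative 3 | 1-[(2S,4R)-2,4-dimethyl-12-phenyldodecyl]-2-ethenyl-1,2-dimethylcyclopropane (ring stereoisomers) | C[C@H](CCCCCCCCc1ccccc1)C[C@H](C)CC1(C)CC1(C)C=C
A6 | alternative 3 | (3R,5R)-3-ethenyl-5-[(2S,4R)-2,4-dimethyl-12-phenyldodecyl]-3,5-dimethyl-1,2-dioxolane | C[C@H](CCCCCCCCc1ccccc1)C[C@H](C)C[C@]1(C)C[C@](C)(C=C)OO1
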